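Assumption: the target has no stereocentre as drawn, and any planar chirality of the cyclophane is taken to be conformationally mobile, so no stereocontrol is planned.

## Structural features

Juglanin A (17) is a 15-membered oxa-bridged metaparacyclophane. Anisole ring A is spanned meta (a4 and a6) and ring B para (b1 and b4). The rings are joined by the diaryl ether oxygen (a6–O–b1) and by a seven-carbon chain that runs from C1 on a4 through the C3 ketone to C7 on b4. Ring A carries methoxy at a1; ring B carries three contiguous oxygens, the ether oxygen at b1, methoxy at b6 and a free hydroxyl at b5, and b5 is ortho to b4. The fragile groups are the free phenol (oxidation, acylation) and the dialkyl ketone, enolisable at C2 and C4; in the intermediates they are the acid-labile dioxolane and the nucleophile-labile aryl ester, while the diaryl ether and the methyl ethers are robust. The real difficulty is the para bridge on ring B: any ground-state macrocyclisation that forms it pays strain and entropy in a single step, and ring B needs three differentiated oxygens. The key step uses the b5 hydroxyl next to the b4–C7 bond: an acyl group on b4 is the product of a 1,3-shift of an acyl group from the b5 oxygen. Once C7 is detached from b4, ring B is the mirror-symmetric 2-methoxyresorcinol pattern. The ring formed contains the ether oxygen, so it is not an all-carbon ring. In the lactone stage the b6 methoxy lies between the bridgeheads b1 and b5, inside the perimeter; in the cyclophane it moves to the periphery.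

## Logic of the disconnections

17 is traced back to 16 without cutting a skeletal bond: the C3 carbonyl is masked as a dioxolane. The mask keeps the dialkyl ketone away from hydride and from light in the preceding steps. The forward step needs only dilute aqueous acid, which the phenol and the aryl ethers tolerate.

16 is traced back to 13 by adding a carbonyl at benzylic C7. An acyl group on b4 ortho to the b5 hydroxyl is the retron of an oxygen-to-carbon acyl shift. The forward step must remove the oxygen of an ortho-hydroxyaryl ketone without acid, so that the ketal stays.

13 is traced back to 10 by cutting b4–C7 and reconnecting C7 to the b5 oxygen. The para bridge becomes a meta,meta-bridged aryl ester of the same ring size, and ring B loses its only carbon substituent. The forward step is a photochemical 1,3-acyl shift and must deliver the acyl group to b4 rather than to b2 or b6, and before CO is lost. No blocking group is placed on b2: it would cost steps, and a halogen there would itself be photolabile. The ketal is kept in 10 for the reasons given under steps 4 and 6.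

10 is traced back to 8 by cutting the ester bond between C7 and the b5 oxygen. This gives an open-chain phenol acid. The forward step is a phenolic macrolactonisation that must run at high dilution and under basic conditions only, because of the ketal.

8 is traced back to 6 and then to 5 by two functional-group changes: the dioxolane returns to the C3 ketone, and the C1–C2 single bond becomes the enone double bond. The enone is the retron of an aldol condensation. The forward steps are a ketalisation in the presence of a carboxyl group (the glycol ester formed alongside is saponified) and a chemoselective alkene hydrogenation.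

5 is traced back to 3 and 4 by cutting C1=C2. C2 to C7 then arrive in one commercial piece with both oxidation levels (C3 ketone, C7 carboxyl) already in place, and C1 is the aldehyde carbon. The forward condensation must take place at the methyl group of 4 and not at C4.

3 is traced back to 1 and 2 by cutting the a6–O bond. Both pieces are commercial, and the symmetry of 2 removes any question of which hydroxyl reacts. The forward step must stop at mono-arylation.

## Other disconnections considered

Alternative 1: The cut is the a4–C1 aryl–alkenyl bond. In the forward direction the aryl bromide and vinyl ketone A1 would be cyclised with Pd(OAc)2, tri(o-tolyl)phosphine and triethylamine. Zerovalent palladium inserts into the a4–Br bond, the terminal alkene inserts at C1, and β-hydride elimination gives the E-enone A2 and closes the 15-membered ring. One hydrogenation over Pd/C would then saturate C1=C2 and remove the benzyl group.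
- In its favour: the site of bond formation is unambiguous, C3 needs no ketal because it is part of the enone, and the end game is one step. On these three points the alternative is better than the chosen plan. It is also thermal and needs no photoreactor.
- Against it here: the para-bridged ring must be closed in the ground state, stiffened further by an E-alkene conjugated to ring A, and the strain is paid in the insertion step at high dilution, where catalyst lifetime is short. Reduction of the C–Br bond, dimerisation, and amine-induced polymerisation or conjugate addition at the vinyl ketone compete.
- Structure and step economy: ring B of A1 must be built as a tetrasubstituted arene with three different oxygen substituents and the chain already at b4, and ring A needs two differentiated handles. The chosen plan takes ring B from a symmetric commercial diol and is estimated to be several steps shorter.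
- Mechanism: the chosen plan closes an easier lactone first and lets light pay for the strain.

Alternative 2: The cuts are a5–a6 and a2–a3, so ring A is built last. In the forward direction piperidinium acetate would condense the aryloxyacetone unit of A3 with its tethered 2-alkylmalondialdehyde. The first condensation closes the macrocycle, the second closes the six-membered ring, and dehydration and tautomerisation give the phenol A4.
- In its favour: aromatisation supplies the driving force for the strained ring, in the same way that the photon does in the chosen plan, so the two are equal on that point. It uses no copper and no aryl halide, and ring B has no regiochemical question. On this last point it is better than the chosen plan.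
- Against it here: this benzannulation is well established mainly for doubly activated ketones or acceptor-substituted malondialdehydes. The aryloxyacetone has two enolisable sites of similar acidity, 2-alkylmalondialdehydes self-condense, and the first bond must be formed as a macrocyclisation with no aromatic driving force yet available.
- Step economy: A4 still needs O-methylation at a1, debenzylation and ketal hydrolysis, three steps against two, and A3 is long to prepare.
- Mechanism: it is the least supported of the four plans by known reaction types.

Alternative 3: The cut is the C6–C7 bond, through the 16-membered benzylic sulfone A5. In the forward direction KOH and CCl4 in tert-butanol would chlorinate next to sulfur at benzylic C7, close the three-membered ring by 1,3-elimination and extrude SO2. The product is the 15-membered alkene A6, whose geometry is irrelevant. Hydrogenation would then saturate the alkene and remove the benzyl group, and acid would free the ketone.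
- In its favour: the concept matches the chosen plan, an easy larger ring followed by a contraction that pays the strain. The new bond can only form between C6 and C7, which is better than the chosen plan on regiochemical certainty. The end game is two steps, equal to the chosen plan.
- Against it here: dichlorocarbene from CCl4 and KOH can attack the electron-rich arenes and the styrene-type product, over-chlorination is possible, and sulfur must be removed completely before the palladium step.
- Step economy: A5 needs a ring B piece with three differentiated oxygens and a benzylic leaving group, a chain with a terminal leaving group and the ketal, a sulfide macrocyclisation and an oxidation, so the sequence is clearly longer.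
- Mechanism: the chosen plan is an isomerisation that uses an oxygen already present in the target and loses no atoms.

Key step: step 6

## Route

Step 1
Reactants: 1 3-bromo-4-methoxybenzaldehyde; 2 2-methoxyresorcinol (2-methoxybenzene-1,3-diol)
Product: 3 3-(3-hydroxy-2-methoxyphenoxy)-4-methoxybenzaldehyde
Conditions: 2 (3 equiv), CuI (10 mol %), N,N-dimethylglycine·HCl (30 mol %), Cs2CO3, 1,4-dioxane, 90 °C, Ar
Reagents that add atoms: none
Why: Ullmann diaryl ether synthesis catalysed by monovalent copper with an amino acid ligand; the two hydroxyls of 2 are equivalent by symmetry, so only mono- over bis-arylation must be controlled, which the threefold excess of the cheap, recoverable diol secures; the aldehyde has no enolisable hydrogen and tolerates carbonate base.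

Step 2
Reactants: 3 3-(3-hydroxy-2-methoxyphenoxy)-4-methoxybenzaldehyde; 4 5-oxohexanoic acid
Product: 5 (E)-7-[3-(3-hydroxy-2-methoxyphenoxy)-4-methoxyphenyl]-5-oxohept-6-enoic acid
Conditions: 4 (1.5 equiv), NaOH (5 equiv), EtOH/H2O, 0 °C → rt; then 1 M HCl to pH 2
Reagents that add atoms: none
Why: Claisen–Schmidt (crossed aldol) condensation; 3 cannot enolise and under hydroxide the methyl ketone condenses at its methyl group rather than at C4 (less hindered enolate, irreversible E1cB dehydration to the conjugated enone); the carboxylate form of 4 shuts off the intramolecular Claisen cyclisation an ester would undergo, and the E alkene is the thermodynamic product.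

Step 3
Reactants: 5 (E)-7-[3-(3-hydroxy-2-methoxyphenoxy)-4-methoxyphenyl]-5-oxohept-6-enoic acid
Product: 6 7-[3-(3-hydroxy-2-methoxyphenoxy)-4-methoxyphenyl]-5-oxoheptanoic acid
Conditions: H2 (1 atm), 10% Pd/C, EtOAc, rt
Reagents that add atoms: none
Why: Catalytic hydrogenation of the conjugated C1=C2 bond; at 1 atm over Pd/C the dialkyl ketone, the phenol and the aryl ethers are not reduced, and C1 bears no benzylic heteroatom that could be hydrogenolysed.

Step 4
Reactants: 6 7-[3-(3-hydroxy-2-methoxyphenoxy)-4-methoxyphenyl]-5-oxoheptanoic acid
Product: 8 4-(2-{2-[3-(3-hydroxy-2-methoxyphenoxy)-4-methoxyphenyl]ethyl}-1,3-dioxolan-2-yl)butanoic acid, via 2-hydroxyethyl ester 7 (not isolated)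
Conditions: HOCH2CH2OH (10 equiv), TsOH·H2O (5 mol %), toluene, Dean–Stark, reflux; then LiOH, THF/MeOH/H2O, rt; cold 0.5 M HCl to pH 4–5
Reagents that add atoms: ethylene glycol, OCCO; lithium hydroxide, [Li+].[OH-]
Why: Acid-catalysed ketalisation with azeotropic removal of water; the carboxyl group is esterified by the glycol alongside (Fischer esterification), so crude 7 is saponified with LiOH, to which the dioxolane is inert; the ketal is needed because an activated 5-oxo acid would close to the six-membered enol lactone in step 5 and a free ketone would interfere in steps 6 and 7.

Step 5
Reactants: 8 4-(2-{2-[3-(3-hydroxy-2-methoxyphenoxy)-4-methoxyphenyl]ethyl}-1,3-dioxolan-2-yl)butanoic acid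
Product: 10 15-membered macrolactone in which the C7 carboxyl of 8 acylates its own ring B hydroxyl at b5 (ring A bridged a4/a6 and ring B bridged b1/b5 with the dioxolane at C3), via acyloxypyridinium salt 9 (not isolated)
Conditions: 2-chloro-1-methylpyridinium iodide (4 equiv), Et3N (8 equiv), MeCN, reflux; 8 added by syringe pump over 10 h (final 1–2 mM)
Reagents that add atoms: none
Why: Mukaiyama macrolactonisation; the carboxylate adds to the 2-chloropyridinium salt to give the acylating agent 9, and at high dilution the internal ring B phenoxide attacks it to close the meta,meta-bridged aryl ester; the medium stays basic throughout so the ketal survives, and phenols are acylated readily by this onium activation.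

Step 6
Reactants: 10 15-membered macrolactone (aryl ester at the b5 oxygen)
Product: 13 7-oxo-juglanin A ethylene ketal (ortho-hydroxyaryl ketone; C7 carbonyl on b4 and free hydroxyl on b5), via acyl–phenoxyl biradical 11 (not isolated), via cyclohexadienone 12 (not isolated)
Conditions: hν (254 nm, low-pressure Hg lamps, quartz), degassed MeCN (2 mM), rt, to partial conversion; recovered 10 recycled
Reagents that add atoms: none
Why: Excitation of the aryl ester chromophore breaks the bond between the b5 oxygen and C7 homolytically to the tethered biradical 11, whose acyl carbon recombines at the ortho carbon b4 to give cyclohexadienone 12; enolisation of 12 restores aromaticity and gives the hydrogen-bonded ortho-hydroxy ketone 13. The closest known reaction type is the photo-Fries rearrangement of aryl esters, which is also established for macrocyclic aryl esters that rearrange to bridged ortho-acylphenols, so this is an application to a new molecule. The ring closed is the 15-membered oxa-bridged metaparacyclophane (a4–a5–a6–O–b1–b2–b3–b4–C7 to C1), formed by radical–radical coupling of C7 with b4 inside the tether while the lactone ring of equal size opens, a net 1,3-acyl shift that moves the bridge from the meta to the para position relative to b1. No stereocentre is created; 12 is chiral at b4 only transiently and racemic. The selectivity needed is coupling at b4 rather than at b2, at b6 or back at oxygen, and coupling before loss of CO. Return to oxygen only regenerates 10, b6 bears methoxy so coupling there cannot aromatise, and b4 is the free ortho carbon next to the departing oxygen and so the least-motion partner, whereas b2 lies across the ring; the short life of the tethered singlet pair should also outrun decarbonylation of a primary acyl radical. The chelated product is deactivated by excited-state proton transfer but absorbs strongly, so irradiation is stopped at partial conversion. The ketal keeps the C3 carbonyl out of ketone photochemistry, and the photon, not a ground-state ring closure, pays for the strain of the para bridge.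

Step 7
Reactants: 13 7-oxo-juglanin A ethylene ketal
Product: 16 juglanin A ethylene ketal (C7 methylene; free b5 hydroxyl), via aryl ethyl carbonate 14 (not isolated), via ortho-quinone methide 15 (not isolated)
Conditions: ClCO2Et, Et3N, THF, 0 °C; then NaBH4, H2O, 0 °C → rt; pH 7 buffer work-up
Reagents that add atoms: none
Why: Reduction of an ortho-acylphenol to the ortho-alkylphenol through its ethyl carbonate; borohydride adds to the C7 ketone of 14, the alkoxide takes over the neighbouring carbonate and ethyl carbonate is expelled to give quinone methide 15, which a second hydride reduces at C7; the medium is neutral to basic, so the ketal and the diaryl ether are untouched.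

Step 8
Reactants: 16 juglanin A ethylene ketal
Product: 17 juglanin A
Conditions: 1 M HCl, THF, rt
Reagents that add atoms: water, O
Why: Acid-catalysed hydrolysis of the 1,3-dioxolane frees the C3 ketone; the phenol, the methyl ethers and the diaryl ether are stable to dilute aqueous acid at room temperature and there is no stereocentre to epimerise.

## Compound list

1 | 3-bromo-4-methoxybenzaldehyde | COc1ccc(C=O)cc1Br | starting material
2 | 2-methoxyresorcinol (2-methoxybenzene-1,3-diol) | COc1c(O)cccc1O | starting material
3 | 3-(3-hydroxy-2-methoxyphenoxy)-4-methoxybenzaldehyde | COc1ccc(C=O)cc1Oc1cccc(O)c1OC | intermediate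
4 | 5-oxohexanoic acid | CC(=O)CCCC(=O)O | starting material
5 | (E)-7-[3-(3-hydroxy-2-methoxyphenoxy)-4-methoxyphenyl]-5-oxohept-6-enoic acid | COc1ccc(/C=C/C(=O)CCCC(=O)O)cc1Oc1cccc(O)c1OC | intermediate
6 | 7-[3-(3-hydroxy-2-methoxyphenoxy)-4-methoxyphenyl]-5-oxoheptanoic acid | COc1ccc(CCC(=O)CCCC(=O)O)cc1Oc1cccc(O)c1OC | intermediate
7 | 2-hydroxyethyl 4-(2-{2-[3-(3-hydroxy-2-methoxyphenoxy)-4-methoxyphenyl]ethyl}-1,3-dioxolan-2-yl)butanoate (not isolated) | COc1ccc(CCC2(OCCO2)CCCC(=O)OCCO)cc1Oc1cccc(O)c1OC | intermediate
8 | 4-(2-{2-[3-(3-hydroxy-2-methoxyphenoxy)-4-methoxyphenyl]ethyl}-1,3-dioxolan-2-yl)butanoic acid | COc1ccc(CCC2(OCCO2)CCCC(=O)O)cc1Oc1cccc(O)c1OC | intermediate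
9 | 1-methyl-2-(acyloxy)pyridinium iodide of acid 8 (not isolated) | COc1ccc(CCC2(OCCO2)CCCC(=O)Oc2cccc[n+]2C)cc1Oc1cccc(O)c1OC.[I-] | intermediate
10 | 15-membered macrolactone, aryl ester at the b5 oxygen, dioxolane at C3 | COc1ccc2cc1Oc1cccc(c1OC)OC(=O)CCCC1(OCCO1)CC2 | intermediate
11 | tethered acyl–phenoxyl biradical from 10 (not isolated) | COc1ccc(CCC2(OCCO2)CCC[C]=O)cc1Oc1cccc([O])c1OC | intermediate
12 | cyclohexadienone from coupling of C7 with b4, racemic at b4 (not isolated) | COc1ccc2cc1OC1=C(OC)C(=O)C(C=C1)C(=O)CCCC1(OCCO1)CC2 | intermediate
13 | 7-oxo-juglanin A ethylene ketal | COc1ccc2cc1Oc1ccc(c(O)c1OC)C(=O)CCCC1(OCCO1)CC2 | intermediate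
14 | ethyl carbonate of 13 at the b5 oxygen (not isolated) | COc1ccc2cc1Oc1ccc(c(OC(=O)OCC)c1OC)C(=O)CCCC1(OCCO1)CC2 | intermediate
15 | ortho-quinone methide with exocyclic b4=C7 bond, geometry undefined (not isolated) | COc1ccc2cc1OC1=C(OC)C(=O)C(=CCCCC3(OCCO3)CC2)C=C1 | intermediate
16 | juglanin A ethylene ketal | COc1ccc2cc1Oc1ccc(c(O)c1OC)CCCCC1(OCCO1)CC2 | intermediate
17 | juglanin A | COc1ccc2cc1Oc1ccc(c(O)c1OC)CCCCC(=O)CC2 | target

## Step count and least certain steps

Total step count: 8. Longest linear sequence: 8 steps, from 1 and 2 to 17; 4 enters at step 2.

**Step 6 (key step).**
- What may go wrong: coupling of the biradical at the wrong ring carbon (b2, or the methoxy-bearing b6 followed by ring-opening of the blocked dienone); loss of CO before coupling; stalling because the product absorbs the light, with secondary photolysis at the diaryl ether on long irradiation; return of the biradical to 10 because closing the strained para bridge is slow.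
- Fallback: it sets out from 1, 4 and 2 and returns at 13, and closes the ring by a copper-mediated etherification.
  - Claisen–Schmidt condensation of 1 with 4 (NaOH, EtOH/H2O) should give (E)-7-(3-bromo-4-methoxyphenyl)-5-oxohept-6-enoic acid F1.
  - Homogeneous hydrogenation with RhCl(PPh3)3 (H2, toluene/EtOH), which spares the aryl bromide, should give 7-(3-bromo-4-methoxyphenyl)-5-oxoheptanoic acid F2.
  - Nencki-type C-acylation of 2 with F2 in BF3·OEt2 at 80 °C should give 7-(3-bromo-4-methoxyphenyl)-1-(2,4-dihydroxy-3-methoxyphenyl)heptane-1,5-dione F3; the two ring positions of 2 open to acylation are equivalent.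
  - Ketalisation (ethylene glycol, TsOH, toluene, Dean–Stark) should take only the dialkyl ketone and give the C3 dioxolane of the bromo diketone F4, the chelated aryl ketone being inert.
  - Intramolecular Ullmann etherification (CuO, K2CO3, pyridine, reflux, high dilution) should arylate only the unchelated b1 hydroxyl para to the acyl group and so give 13.

**Step 5.**
- What may go wrong: intermolecular acylation to cyclic dimer and oligomers outrunning ring closure, because the b6 methoxy becomes intra-annular and the phenol is hindered and hydrogen bonded; ketene formation from the activated acid under amine base.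
- Fallback: it sets out from 8 and returns at 10, and separates activation from ring closure. EDC·HCl and pentafluorophenol in CH2Cl2 at 0 °C, with no acyl-transfer catalyst so that the hindered internal phenol does not compete, should give the pentafluorophenyl ester of 8 F5. Slow addition of F5 to Cs2CO3 in MeCN at 60 °C (1 mM) should close the ring by attack of the cesium phenoxide on the preformed active ester.

**Step 1.**
- What may go wrong: arylation of both hydroxyls, slow coupling between two ortho-methoxy partners, and oxidation of the electron-rich diol in the presence of copper.
- Fallback: it sets out from 2 and returns at 6, and desymmetrises the diol first. Benzyl bromide and K2CO3 in acetone with excess 2 should give 3-(benzyloxy)-2-methoxyphenol F6. The same copper-catalysed coupling with 1 should give 3-[3-(benzyloxy)-2-methoxyphenoxy]-4-methoxybenzaldehyde F7. Claisen–Schmidt condensation with 4 should give (E)-7-{3-[3-(benzyloxy)-2-methoxyphenoxy]-4-methoxyphenyl}-5-oxohept-6-enoic acid F8. Hydrogenation over Pd/C then saturates the alkene and removes the benzyl group in one operation to give 6.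

**Step 7.**
- What may go wrong: reduction stopping after the first hydride transfer, because expulsion of the carbonate needs an exocyclic double bond at b4 inside the strained bridge; cleavage of the carbonate back to the phenol before the ketone is reduced.
- Fallback: it sets out from 13 and returns at 16, and uses catalytic hydrogenolysis in place of the quinone methide pathway. NaBH4 in MeOH/THF at 0 °C should give the racemic benzylic alcohol 7-hydroxy-juglanin A ethylene ketal F9. Hydrogenolysis of its benzylic C–O bond (H2, 10% Pd/C, EtOAc/AcOH, rt) should give 16. Any ketal lost in the acetic acid is of no consequence, because step 8 removes it.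

## Further compounds

F1 | step 6 | (E)-7-(3-bromo-4-methoxyphenyl)-5-oxohept-6-enoic acid | COc1ccc(/C=C/C(=O)CCCC(=O)O)cc1Br
F2 | step 6 | 7-(3-bromo-4-methoxyphenyl)-5-oxoheptanoic acid | COc1ccc(CCC(=O)CCCC(=O)O)cc1Br
F3 | step 6 | 7-(3-bromo-4-methoxyphenyl)-1-(2,4-dihydroxy-3-methoxyphenyl)heptane-1,5-dione | COc1ccc(CCC(=O)CCCC(=O)c2ccc(O)c(OC)c2O)cc1Br
F4 | step 6 | 4-{2-[2-(3-bromo-4-methoxyphenyl)ethyl]-1,3-dioxolan-2-yl}-1-(2,4-dihydroxy-3-methoxyphenyl)butan-1-one | COc1ccc(CCC2(OCCO2)CCCC(=O)c2ccc(O)c(OC)c2O)cc1Br
F5 | step 5 | pentafluorophenyl 4-(2-{2-[3-(3-hydroxy-2-methoxyphenoxy)-4-methoxyphenyl]ethyl}-1,3-dioxolan-2-yl)butanoate | COc1ccc(CCC2(OCCO2)CCCC(=O)Oc2c(F)c(F)c(F)c(F)c2F)cc1Oc1cccc(O)c1OC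
F6 | step 1 | 3-(benzyloxy)-2-methoxyphenol | COc1c(O)cccc1OCc1ccccc1
F7 | step 1 | 3-[3-(benzyloxy)-2-methoxyphenoxy]-4-methoxybenzaldehyde | COc1ccc(C=O)cc1Oc1cccc(OCc2ccccc2)c1OC
F8 | step 1 | (E)-7-{3-[3-(benzyloxy)-2-methoxyphenoxy]-4-methoxyphenyl}-5-oxohept-6-enoic acid | COc1ccc(/C=C/C(=O)CCCC(=O)O)cc1Oc1cccc(OCc2ccccc2)c1OC
F9 | step 7 | 7-hydroxy-juglanin A ethylene ketal (racemic benzylic alcohol) | COc1ccc2cc1Oc1ccc(c(O)c1OC)C(O)CCCC1(OCCO1)CC2
A1 | alternative 1 | 7-[2-(benzyloxy)-4-(5-bromo-2-methoxyphenoxy)-3-methoxyphenyl]hept-1-en-3-one | COc1ccc(Br)cc1Oc1ccc(CCCCC(=O)C=C)c(OCc2ccccc2)c1OC
A2 | alternative 1 | 1,2-dehydro-juglanin A benzyl ether (E-enone) | COc1ccc(/C=C/C(=O)CCCC2)cc1Oc1ccc2c(OCc3ccccc3)c1OC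
A3 | alternative 2 | 2-[2-(2-{4-[2-(benzyloxy)-3-methoxy-4-(2-oxopropoxy)phenyl]butyl}-1,3-dioxolan-2-yl)ethyl]propanedial | CC(=O)COc1ccc(CCCCC2(OCCO2)CCC(C=O)C=O)c(OCc2ccccc2)c1OC
A4 | alternative 2 | macrocyclic ring A phenol (hydroxyl at a1; ketal and benzyl ether retained) | Oc1ccc2cc1Oc1ccc(c(OCc3ccccc3)c1OC)CCCCC1(OCCO1)CC2
A5 | alternative 3 | 16-membered benzylic sulfone (sulfonyl group between C6 and C7; ketal and benzyl ether retained) | COc1ccc2cc1Oc1ccc(c(OCc3ccccc3)c1OC)CS(=O)(=O)CCCC1(OCCO1)CC2
A6 | alternative 3 | 6,7-dehydro-juglanin A ketal benzyl ether (E drawn) | COc1ccc(CCC2(OCCO2)CC/C=C/c2ccc3c(OC)c2OCc2ccccc2)cc1O3
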